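1. In elm, alder and maple partner is charged at 155 mM against 31 mM of substrate, so making product from the whole charge of substrate uses 20.0% of the partner. I therefore treat partner as roughly constant. The step substrate + partner ⇌ product is then pseudo-first-order in substrate, with partner folded into the forward constant.

| flask | substrate | partner | temperature | remark | time |
|---|---|---|---|---|---|
| south-west | 31 mM | 78 mM | 48 °C | run made earlier |  |
| north-west | 31 mM | 310 mM | 75 °C | run made earlier |  |
| elm | 31 mM | 155 mM | 35 °C |  | 4.0 h |
| alder | 31 mM | 155 mM | 85 °C |  | 4.0 h |
| maple | 31 mM | 155 mM | 60 °C |  | 4.0 h |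

- south-west (time / min: product / %, substrate / %): 6.00: 2.2, 47.3; 10.0: 4.1, 46.3; 15.0: 5.5, 45.8; 25.0: 7.7, 45.6; 40.0: 10.3, 44.0; 80.0: 14.7, 43.1
- north-west (time / min: product / %, substrate / %): 1.33: 13.1, 48.2; 4.00: 26.3, 42.7; 6.00: 31.9, 40.7; 12.0: 36.5, 38.1; 15.0: 37.3, 38.0; 20.0: 37.7, 37.7

(standard deviation of a reading: 0.3 percentage points)

* which flask leads in amount of product, in percent of the substrate charged ("all alike" within 1.5 percentage points) (elm / alder / maple / all alike)
* how much product is there at the end, in percent of the substrate charged: elm
* how much product is there at the end, in percent of the substrate charged: alder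
* how much product is there at the end, in percent of the substrate charged: maple



2. At a plateau, forward and back rates are equal, so product over substrate is proportional to partner. The north-west run comes close to such a plateau: product reads 0.4 percentage points higher over its last interval, and product and substrate both read 37.7%. Their sum is 75.4% of the charge, but the ratio doesn't need the missing rest.

3. That ratio of readings, divided by the charged partner, gives 3.23 M⁻¹ at 75 °C; I call this the plateau ratio per partner.

4. The south-west run at 48 °C already reads 4.37 M⁻¹ at its last reading, more than at 75 °C, and its product still gained 4.4 points over the last interval. The two runs differ in partner as well, but the ratio is already divided by the charge, so I take the plateau ratio per partner to fall as the flask gets warmer.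

5. My reckoning: at 155 mM of partner and 75 °C the ratio is 0.500. Maple, at 60 °C, should stand above that and alder, at 85 °C, below it. Elm, at 35 °C, is colder than maple, so I expect its plateau to lie higher, but it may still be climbing at the end.

6. The forecast gives percentages where I give a ratio: 30% for elm, 20% for alder and 26.3% for maple, with elm leading. It holds that “alder and maple reach equilibrium”.

7. The flasks give 29.5% in elm, 20.0% in alder and 25.8% in maple, so elm leads and the forecast stands. Maple's ratio is 0.630 and alder's is 0.430.

    2 substrate ⇌ resting dimer, settled at all times (K = 43.0 M⁻¹, ΔH = −10.0 kJ mol⁻¹)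
    substrate + partner ⇌ product (K = 8.40 M⁻¹, k = 0.0510 M⁻¹ min⁻¹, Ea = 63.0 kJ mol⁻¹, ΔH = −16.0 kJ mol⁻¹)
    partner ⇌ dormant form (K = 0.240, k = 0.170 min⁻¹, Ea = 84.0 kJ mol⁻¹, ΔH = −2.00 kJ mol⁻¹)
    (constants at 35 °C)

In maple the relaxation half-life of substrate + partner ⇌ product by that step alone, 0.111 h, is short against the time of 4.0 h, and product stands at 25.8% after 2.00 h and 25.8% after 4.00 h. Maple's plateau ratio per partner is thus 4.07 M⁻¹, above the 3.23 M⁻¹ read at 75 °C. Partner left, as a share of its own charge, stands at 77% in maple and 79% in a neighbour like maple but charged with 620 mM of partner. For that neighbour the plateau ratio per partner gives 2.52, and its 63.3% of product over 24.6% of substrate reads 2.57.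

The readings were generated by integration with constants of no real substance, and the scatter is random.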